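At the reading, 90 min after mixing, Sunday's, Tuesday's and Monday's flasks differ in their charge of free catalyst, and the question is what each then holds.

| flask | starting material | coupling partner | free catalyst | remark | time |
|---|---|---|---|---|---|
| blue | 0.050 M | 0.15 M | 1.2 mM | run made earlier |  |
| grey | 0.050 M | 0.15 M | 2.1 mM | run made earlier |  |
| green | 0.050 M | 0.15 M | 3.1 mM | run made earlier |  |
| Sunday's | 0.050 M | 0.150 M | 1.1 mM |  | 1.5 h |
| Tuesday's | 0.050 M | 0.150 M | 2.2 mM |  | 1.5 h |
| Monday's | 0.050 M | 0.150 M | 4.4 mM |  | 1.5 h |

| run | time / min | starting material / % | over-reaction product / % | catalyst intermediate B / % | target / % |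
|---|---|---|---|---|---|
| blue | 8.00 | 87.7 | 7.5 | 0.3 | 5.1 |
| blue | 25.0 | 66.7 | 28.2 | 0 | 4.6 |
| blue | 40.0 | 53.9 | 42.3 | 0 | 3.4 |
| blue | 60.0 | 40.8 | 55.3 | 0.2 | 3.3 |
| blue | 90.0 | 27.7 | 69.7 | 0 | 2.6 |
| grey | 20.0 | 57.6 | 34.7 | 0 | 7.6 |
| grey | 40.0 | 35.3 | 58.6 | 0 | 5.2 |
| grey | 50.0 | 28.5 | 66.4 | 0 | 4.4 |
| grey | 80.0 | 15.5 | 81.2 | 0.4 | 2.7 |
| grey | 90.0 | 12.8 | 84.0 | 0.7 | 2.4 |
| green | 8.00 | 71.5 | 16.7 | 0 | 12.1 |
| green | 15.0 | 54.1 | 35.1 | 0 | 10.8 |
| green | 25.0 | 38.0 | 52.9 | 0 | 9.1 |
| green | 50.0 | 17.7 | 77.7 | 0.2 | 4.1 |
| green | 90.0 | 6.6 | 91.8 | 0.7 | 1.9 |

(each reading ± 0.3 percentage points)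

- what was read earlier has a scatter of 0.3 percentage points, one standard deviation

- which of these there is most of at the end, counted by the starting material in it, Sunday's (target / starting material / catalyst intermediate B / over-reaction product)
- which of these there is most of at the end, counted by the starting material in it, Tuesday's (target / starting material / catalyst intermediate B / over-reaction product)
- which of these there is most of at the end, counted by the starting material in it, Monday's (target / starting material / catalyst intermediate B / over-reaction product)
- amount of the one of these that there is most of at the end, in percent of the starting material charged, Sunday's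
- amount of the one of these that there is most of at the end, in percent of the starting material charged, Tuesday's
- amount of the one of these that there is most of at the end, in percent of the starting material charged, Monday's

Two chemists reckon with the same clock. Sunday's 90 min are worth 82.5 min of blue's time: this is the equivalent time τ, clock time multiplied by catalyst charge over blue's catalyst charge. Tuesday's stands at 165 min and Monday's at 330 min. The clock looks sound: blue at 60.0 min, green at 64.6 min of τ and grey at 70.0 min of τ read 40.8%, 38.0% and 35.3% of starting material, one falling curve across the runs.

The first chemist holds a straight pseudo-first-order decay in τ, with the rate 0.0164 min⁻¹ read from blue's first point. That gives Sunday's 25.8% of starting material. Blue's last readings add up to 100%, so over-reaction product is what remains after starting material and target. With blue's final 2.6% of target, that is 71.6%. In support, at green's first point, τ = 20.7 min, the decay gives 71.2%, where 71.5% was read.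

The second chemist, whose side I take, answers that the same decay gives 22.8% at blue's end, where 27.7% was read, with a scatter of 0.3 percentage points. The curve bends, so it must be read rather than drawn straight. Between grey's readings at τ = 70.0 min and 87.5 min, Sunday's comes out at 30.3% of starting material, hence 67.1% of over-reaction product, less than the first chemist's figure. Between the ends of grey and green, at τ = 158 min and 233 min, Tuesday's comes out at 12.0%, hence 85.6%. Monday's lies past green, so the same slope is extended to 2.79%, hence 95.3%.

The forecast, on the second chemist's side “with slowing that tracks conversion”, names over-reaction product in each flask, at 66.8%, 85.3% and 94%, a little under my Sunday figure and my Monday figure.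

Sunday's ends with over-reaction product at 66.9%, Tuesday's at 85.6% and Monday's at 96.3%, so the bent curve stands and the straight decay keeps the early stretch, up to about τ = 20.7 min.

    coupling partner + free catalyst ⇌ catalyst intermediate A (K = 3.00 M⁻¹, k = 1.60 M⁻¹ s⁻¹)
    starting material + catalyst intermediate A ⇌ catalyst intermediate B (K = 43.1 M⁻¹, k = 1.03 M⁻¹ s⁻¹)
    catalyst intermediate B → released group + catalyst intermediate C (k = 0.173 s⁻¹)
    catalyst intermediate C → free catalyst + target (k = 0.203 s⁻¹)
    coupling partner + target → over-reaction product (k = 0.0318 M⁻¹ s⁻¹)

Tuesday's at 0.750 h has Sunday's τ, within rounding, and holds 30.4% of starting material against Sunday's final 30.7%, but 4.96% of target against 2.35%. At the same τ of 82.5 min, a flask like Sunday's with 0.26 M of coupling partner ends with 15.8% of starting material.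

All runs are simulated for substances that don't exist; noise was put on by code.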